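## Structural features

The target 29 is a 5,6-dihydro-2H-pyran-2-one (ring A: O, C1–C5) whose C5 carbon carries a ten-carbon chain ending in a phenyl group. Atoms are numbered from the lactone carbonyl C1 to the benzylic carbon C15. The chain begins with a Z alkene (C6=C7) bonded directly to the ring stereocentre C5 (S), then carries hydroxyls at C9 (R), C11 (S) and C13 (R), with C9/C11 syn and C11/C13 anti. No two stereocentres are adjacent: C9, C11 and C13 are 1,3-related, and C5 and C9 are 1,5-related across the alkene. The fragile parts are the conjugated lactone (bases open it or eliminate the C5 oxygen, which is both allylic and acylated), the Z alkene and the free triol. The real difficulty is the remote C5/C9 relationship together with the Z geometry between the two centres, since neither has a neighbour that could relay control; the 1,3-diol is routine by comparison. The unit O5–C5–C6=C7–C8–C9–O9 is a Z-5-alkoxyalk-3-en-1-ol. The key step makes exactly this unit in one bond-forming event: an allyltin trichloride chelated by the C5 ether oxygen adds through C8 to a C9 aldehyde.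

## Logic of the disconnections

29 ⇒ 28. The three O–Si bonds at C9, C11 and C13 are cut last. One kind of silyl ether on all three hydroxyls lets a single acidic fluoride treatment finish the synthesis. The demand is that the deprotection spares the unsaturated lactone, so basic fluoride is excluded.

28 ⇒ 26 (through 27). The lactone C1–O5 bond is cut and O5 is given a naphthylmethyl group. A Z-enoate with a δ-oxygen is a latent ring A, and the ether on O5 is the ligand the key step needs, so its removal is postponed until ring closure is wanted. The forward step needs an oxidative ether cleavage that leaves two Z alkenes and three silyl ethers alone, and a Z C2=C3 bond so that the ring can close.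

26 ⇒ 24 + 25. The C2=C3 bond is cut. C1 and C2 then come from a commercial phosphonate. The forward olefination must be Z-selective and must not eliminate the β-naphthylmethoxy group of 24.

24 ⇒ 23 ⇒ 22 ⇒ 21. These are oxidation-level and protecting-group changes at C3 and C9. C3 must pass through the key step as a silyl ether, because an aldehyde or ester there would compete for tin. C9 is silylated so that later intermediates are single, fully protected compounds. The demand is selective cleavage of one primary silyl ether beside three secondary ones.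

21 ⇒ 12 + 19. The C8–C9 bond is cut; this is the strategic step. It splits the chain into a C3–C8 piece and a C9–C15 piece of similar size, and lets C5 fix both C9 and the C6=C7 geometry. The forward step requires 12 to be 4S with a donor ether on that oxygen and tin on C8. It requires 19 to carry only non-chelating silyl ethers. Naphthylmethyl is kept on O5 because it tolerates SnCl4 better than a methoxybenzyl ether and is still removable with DDQ.

12 ⇒ 9 + 10. The C8–Sn bond is cut. The forward displacement must occur at the primary carbon (SN2, not SN2′) and keep the E alkene.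

9 ⇒ 8 ⇒ 6 + 7. C8 is taken back to the ester level and the O5–CH2 bond of the ether is cut. Etherification is placed on 6 and done without base, because the alkoxide of a γ-hydroxy enoate is unstable.

6 ⇒ 5 ⇒ 1 + 2 + 3. The C6=C7 bond and the C5–O bond are cut. C5 is created catalytically from an achiral aldehyde, and C7 and C8 arrive with the E alkene from the phosphonate. No protecting group is needed on the C8 oxygen, which keeps this branch to five steps. The demand is enantiocontrol by the D-proline catalyst.

19 ⇒ 18 ⇒ 17. C9 is taken back to an ester and the two silyl groups are removed. The ester is the oxidation level at which the diol is assembled.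

17 ⇒ 16. The C11 carbinol is traced to a ketone. The existing C13 hydroxyl directs an anti-selective reduction, so C11 needs no reagent of its own.

16 ⇒ 14 + 15. The C10–C11 bond is cut (Claisen condensation). C9 and C10 come from an acetate ester. The forward step must acylate a free β-hydroxy ester without protecting it.

14 ⇒ 13. The C13 carbinol is traced to the ketone of a commercial β-keto ester. Asymmetric hydrogenation sets the first stereocentre of this branch with a reliable sense.

## Other disconnections considered

Alternative 1: The cut is at C9–C10 and C11–C12, so that C8–C13 come from three two-carbon aldehydes. In the forward step 2-deoxy-D-ribose-5-phosphate aldolase would add two molecules of acetaldehyde A2 in turn to chloroacetaldehyde A1, and the syn dihydroxy aldehyde would close to the lactol A3.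
- In its favour: one catalytic step from commodity aldehydes sets C9 and C11 with enzyme-level control. For these two centres this is better than the chosen plan in step count, cost and absence of tin.
- Against it here: A3 delivers C13 as a lactol carbon with no stereocentre and no phenethyl group, so the 11,13-anti relationship must still be built by chain extension and a directed reduction. C8 arrives as a chloromethyl group. A carbanion at C8 would eliminate the C9 oxygen, so C7 can only be attached by displacement chemistry. The Z alkene and C5 would then need further separate operations.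
- Comparison: structurally A3 fits the syn C9/C11 pair very well but leaves the C5/C9 relationship across the alkene unsolved. Mechanistically the enzyme is at least the equal of steps 8 and 11 for absolute control. In step economy the early gain is expected to be spent on C13, C8 and the alkene, so the total should be no shorter.

Alternative 2: The cut lies inside a six-membered ring, at the C8–C13 bond of the meso ketone A4. In the forward step a peracid with a chiral N,N'-dioxide complex of Sc(OTf)3 would make one of the two enantiotopic ring bonds migrate. This gives the seven-membered lactone A5, in which C8 is bound to oxygen and C13 is the acyl carbon.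
- In its favour: it uses the hidden symmetry of the C8–C13 syn-diol, which the chosen plan does not use; on that point it is the better design. Its two termini also emerge differentiated, which is better than A3 for later work at C13.
- Against it here: the two migrating methylene groups of A4 differ only through remote silyloxy centres, so the enantiotopic choice is demanding. A β-silyloxy ketone can eliminate under Lewis acid. A4 itself takes several operations to prepare. C8 again arrives oxygenated and must become a CH2 bonded to C7 by displacement next to a silyloxy group, and C5 and the Z alkene again need their own steps.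
- Comparison: in mechanism, catalyst discrimination of a meso ketone is less secure than the chelate-controlled chair of step 11 or the directed reduction of step 8. In step economy it is expected to be comparable or longer.

Alternative 3: The cut is the C6=C7 bond itself. In the forward step the bis-alkoxysilane A6, which ties O5 and O9 through a diisopropylsilylene unit, would undergo ring-closing metathesis with (H2IMes)(PCy3)Cl2Ru=CHPh, the second-generation Grubbs catalyst. The product is the eight-membered silaketal A7.
- In its favour: the Z geometry is enforced by ring size, which is at least the equal of step 11 and arguably more certain. C5 and C9 are each set by an independent reagent-controlled step, so nothing depends on remote induction. No stoichiometric tin is used.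
- Against it here: two separate asymmetric operations are needed, for example an allylation of 19 for C9 and a separate route to the C5 vinyl carbinol. The unsymmetrical silaketal must be assembled in two stages while avoiding symmetrical by-products. Eight-membered ring closure needs dilution and competes with oligomerisation. After the tether is removed, O5 and O9 are freed together.
- Comparison: in stereochemical reliability this route is the equal of the chosen plan or better. In step economy it is expected to be two or three operations longer, because step 11 forms the C–C bond, the alkene geometry and the C9 centre at once.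

Key step: step 11

Assumption: 1, 7, 13 and 25 are taken as purchasable (7 is otherwise one operation from naphthalen-2-ylmethanol and trichloroacetonitrile); checking 12, 19 and 21 centre by centre against 29 shows them consistent (C5 S, C9 R, C11 S, C13 R in the numbering of 29) and needing no correction; the CIP label of C11 changes with its neighbours (S in 19, R in 21, S from 22 on) although the centre is never touched.

## Steps

Step 1
Reactants: 1 4-(tert-butyldimethylsilyloxy)butanal; 2 nitrosobenzene; 3 triethyl phosphonoacetate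
Product: 5 ethyl (2E,4S)-4-(anilinooxy)-6-(tert-butyldimethylsilyloxy)hex-2-enoate, via α-anilinooxy aldehyde 4 (not isolated)
Conditions: D-proline (20 mol%), DMSO, rt; then 3, LiCl, DBU, MeCN, 0 °C
Reagents that add atoms: none
Why: Proline-catalysed α-aminoxylation (the enamine attacks the nitroso oxygen, which is held by the carboxylic acid) followed in the same flask by a Masamune–Roush Horner–Wadsworth–Emmons olefination; D-proline should give the S centre that becomes C5, and the stabilised phosphonate should give the E-enoate before the α-oxygenated aldehyde can epimerise.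

Step 2
Reactants: 5 ethyl (2E,4S)-4-(anilinooxy)-6-(tert-butyldimethylsilyloxy)hex-2-enoate
Product: 6 ethyl (2E,4S)-6-(tert-butyldimethylsilyloxy)-4-hydroxyhex-2-enoate
Conditions: Cu(OAc)2 (30 mol%), EtOH, rt
Reagents that add atoms: none
Why: Copper-mediated scission of the weak N–O bond of an O-alkyl-N-arylhydroxylamine, the usual unmasking of α-aminoxylation products; the conjugated alkene, the silyl ether and the carbinol centre should not be affected.

Step 3
Reactants: 6 ethyl (2E,4S)-6-(tert-butyldimethylsilyloxy)-4-hydroxyhex-2-enoate; 7 naphthalen-2-ylmethyl 2,2,2-trichloroacetimidate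
Product: 8 ethyl (2E,4S)-6-(tert-butyldimethylsilyloxy)-4-(naphthalen-2-ylmethoxy)hex-2-enoate
Conditions: TfOH (5 mol%), CH2Cl2/cyclohexane, 0 °C
Reagents that add atoms: none
Why: Acid-catalysed trichloroacetimidate etherification avoids the alkoxide of a γ-hydroxy enoate, which would undergo conjugate addition or isomerisation; catalytic acid in an apolar medium at 0 °C should leave the primary silyl ether in place and does not touch the stereocentre.

Step 4
Reactants: 8 ethyl (2E,4S)-6-(tert-butyldimethylsilyloxy)-4-(naphthalen-2-ylmethoxy)hex-2-enoate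
Product: 9 (2E,4S)-6-(tert-butyldimethylsilyloxy)-4-(naphthalen-2-ylmethoxy)hex-2-en-1-ol
Conditions: iBu2AlH (2.5 equiv), CH2Cl2, −78 °C; aq. potassium sodium tartrate
Reagents that add atoms: none
Why: 1,2-Reduction of a conjugated ester by iBu2AlH at low temperature gives the E-allylic alcohol; both ethers and the alkene geometry are inert to the reagent.

Step 5
Reactants: 9 (2E,4S)-6-(tert-butyldimethylsilyloxy)-4-(naphthalen-2-ylmethoxy)hex-2-en-1-ol; 10 tributyltin hydride
Product: 12 tributyl[(2E,4S)-6-(tert-butyldimethylsilyloxy)-4-(naphthalen-2-ylmethoxy)hex-2-en-1-yl]stannane, via allylic mesylate 11 (not isolated)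
Conditions: n-BuLi, THF, −78 °C; MsCl; then Bu3SnLi (from 10 and LiN(iPr)2, THF, 0 °C), −78 → −40 °C
Reagents that add atoms: methanesulfonyl chloride CS(=O)(=O)Cl (its atoms stay only in 11)
Why: One-flask activation and displacement: the lithium alkoxide is mesylated and Bu3SnLi displaces the primary allylic mesylate by SN2 at the unhindered terminus, a standard preparation of allylstannanes from allylic alcohols; the E geometry and the ether-bearing centre should be retained.

Step 6
Reactants: 13 ethyl 3-oxo-5-phenylpentanoate
Product: 14 ethyl (3R)-3-hydroxy-5-phenylpentanoate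
Conditions: H2 (10 bar), RuCl2[(R)-BINAP] (0.5 mol%), EtOH, 60 °C
Reagents that add atoms: none
Why: Noyori asymmetric hydrogenation of a β-keto ester; the ester-chelated ketone is reduced by the (R)-BINAP ruthenium hydride from the face that gives the 3R alcohol, which becomes C13.

Step 7
Reactants: 14 ethyl (3R)-3-hydroxy-5-phenylpentanoate; 15 tert-butyl acetate
Product: 16 tert-butyl (5R)-5-hydroxy-3-oxo-7-phenylheptanoate
Conditions: 15 (4 equiv), LiN(iPr)2 (4 equiv), THF, −78 °C; then 14, −78 → −30 °C
Reagents that add atoms: none
Why: Crossed Claisen condensation: excess lithium enolate of 15 first deprotonates the hydroxyl and then acylates at the ethyl ester, and the product is stored as its enolate so that it is not attacked again; the carbinol centre is not enolisable and should stay intact.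

Step 8
Reactants: 16 tert-butyl (5R)-5-hydroxy-3-oxo-7-phenylheptanoate
Product: 17 tert-butyl (3S,5R)-3,5-dihydroxy-7-phenylheptanoate
Conditions: Me4NBH(OAc)3, MeCN/AcOH (1:1), −30 °C
Reagents that add atoms: none
Why: Evans–Saksena reduction: the C13 hydroxyl exchanges onto boron and hydride is delivered intramolecularly through a chair, which should give the 1,3-anti diol and so set C11 (3S in 17).

Step 9
Reactants: 17 tert-butyl (3S,5R)-3,5-dihydroxy-7-phenylheptanoate
Product: 18 tert-butyl (3S,5R)-3,5-bis(tert-butyldimethylsilyloxy)-7-phenylheptanoate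
Conditions: TBSCl (3 equiv), imidazole (6 equiv), DMF, 40 °C
Reagents that add atoms: tert-butyldimethylsilyl chloride CC(C)(C)[Si](C)(C)Cl
Why: Standard silylation of both secondary alcohols; the chloride with imidazole is preferred to the silyl triflate so that the tert-butyl ester is not attacked.

Step 10
Reactants: 18 tert-butyl (3S,5R)-3,5-bis(tert-butyldimethylsilyloxy)-7-phenylheptanoate
Product: 19 (3S,5R)-3,5-bis(tert-butyldimethylsilyloxy)-7-phenylheptanal
Conditions: iBu2AlH (1.1 equiv), toluene, −78 °C; MeOH at −78 °C, then aq. potassium sodium tartrate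
Reagents that add atoms: none
Why: Partial reduction of an ester by iBu2AlH; the aluminium hemiacetal of the hindered ester should survive at −78 °C until the cold quench and then release the aldehyde, and the β-silyloxy centre cannot epimerise.

Step 11
Reactants: 12 tributyl[(2E,4S)-6-(tert-butyldimethylsilyloxy)-4-(naphthalen-2-ylmethoxy)hex-2-en-1-yl]stannane; 19 (3S,5R)-3,5-bis(tert-butyldimethylsilyloxy)-7-phenylheptanal
Product: 21 (3S,4Z,7R,9R,11R)-1,9,11-tris(tert-butyldimethylsilyloxy)-3-(naphthalen-2-ylmethoxy)-13-phenyltridec-4-en-7-ol, via chelated allyltin trichloride 20 (not isolated)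
Conditions: SnCl4 (1.3 equiv), CH2Cl2, −78 °C, 5 min; then 19, −78 °C, 1 h; aq. NaHCO3
Reagents that add atoms: tin tetrachloride Cl[Sn](Cl)(Cl)Cl (its atoms stay only in 20)
Why: SnCl4 (tetravalent tin) attacks C6 of 12 on the face held by the naphthylmethyl ether oxygen while the tributyltin group leaves C8 (SE2′ transmetalation), giving the allyltin trichloride 20 in which O5 is bound to tin in a four-membered chelate with the vinyl group and the C4 chain trans. Aldehyde 19 then binds the same tin and C8 attacks the carbonyl carbon through a six-membered chair in which the chelated substituent α to tin is axial and the aldehyde chain equatorial, so the C8–C9 bond, the Z C6=C7 alkene and the C9 carbinol arise in one event. The closest known reaction type is the tin tetrachloride-promoted addition of 4-alkoxyalk-2-enylstannanes to aldehydes, which gives Z-5-alkoxyalk-3-en-1-ols with 1,5-induction. No ring is closed; the six-membered array exists only in the transition state. C9 is controlled by C5: in this chair the 5S chelate exposes the Re face of the aldehyde, which corresponds to 9R. The step needs reaction at C8 rather than C6, Z selectivity, and dominance of the reagent over the C11 silyl ether; all three should follow from the tin–oxygen chelate, because a β-silyloxy group is a weak director in a closed transition state. Forming 20 at −78 °C before 19 is added keeps free SnCl4 away from the aldehyde and limits 1,2-elimination of the β-alkoxytin unit.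

Step 12
Reactants: 21 (3S,4Z,7R,9R,11R)-1,9,11-tris(tert-butyldimethylsilyloxy)-3-(naphthalen-2-ylmethoxy)-13-phenyltridec-4-en-7-ol
Product: 22 (3S,4Z,7R,9S,11R)-1,7,9,11-tetrakis(tert-butyldimethylsilyloxy)-3-(naphthalen-2-ylmethoxy)-13-phenyltridec-4-ene
Conditions: TBSOTf, 2,6-lutidine, CH2Cl2, −78 → 0 °C
Reagents that add atoms: tert-butyldimethylsilyl triflate CC(C)(C)[Si](C)(C)OS(=O)(=O)C(F)(F)F
Why: Silyl triflate with a hindered base silylates the secondary homoallylic alcohol under conditions mild enough for the allylic ether and the Z alkene.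

Step 13
Reactants: 22 (3S,4Z,7R,9S,11R)-1,7,9,11-tetrakis(tert-butyldimethylsilyloxy)-3-(naphthalen-2-ylmethoxy)-13-phenyltridec-4-ene
Product: 23 (3S,4Z,7R,9S,11R)-7,9,11-tris(tert-butyldimethylsilyloxy)-3-(naphthalen-2-ylmethoxy)-13-phenyltridec-4-en-1-ol
Conditions: HF·pyridine, pyridine, THF, 0 °C → rt
Reagents that add atoms: none
Why: Buffered HF·pyridine should remove the unhindered primary silyl ether much faster than the three secondary ones (steric discrimination in silyl ether cleavage).

Step 14
Reactants: 23 (3S,4Z,7R,9S,11R)-7,9,11-tris(tert-butyldimethylsilyloxy)-3-(naphthalen-2-ylmethoxy)-13-phenyltridec-4-en-1-ol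
Product: 24 (3S,4Z,7R,9S,11R)-7,9,11-tris(tert-butyldimethylsilyloxy)-3-(naphthalen-2-ylmethoxy)-13-phenyltridec-4-enal
Conditions: Dess–Martin periodinane, pyridine, CH2Cl2, 0 °C → rt
Reagents that add atoms: none
Why: Dess–Martin oxidation under pyridine buffering gives the β-alkoxy aldehyde without conditions that would eliminate the naphthylmethoxy group.

Step 15
Reactants: 24 (3S,4Z,7R,9S,11R)-7,9,11-tris(tert-butyldimethylsilyloxy)-3-(naphthalen-2-ylmethoxy)-13-phenyltridec-4-enal; 25 methyl bis(2,2,2-trifluoroethoxy)phosphorylacetate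
Product: 26 methyl (2Z,5S,6Z,9R,11S,13R)-9,11,13-tris(tert-butyldimethylsilyloxy)-5-(naphthalen-2-ylmethoxy)-15-phenylpentadeca-2,6-dienoate
Conditions: 25, KN(SiMe3)2, 18-crown-6, THF, −78 °C
Reagents that add atoms: none
Why: Still–Gennari variant of the Horner–Wadsworth–Emmons reaction: the trifluoroethyl phosphonate anion with a dissociated potassium ion eliminates quickly from the kinetic adduct and should give the Z-enoate; the weakly basic anion at −78 °C should not trigger β-elimination.

Step 16
Reactants: 26 methyl (2Z,5S,6Z,9R,11S,13R)-9,11,13-tris(tert-butyldimethylsilyloxy)-5-(naphthalen-2-ylmethoxy)-15-phenylpentadeca-2,6-dienoate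
Product: 28 (6S)-6-[(1Z,4R,6S,8R)-4,6,8-tris(tert-butyldimethylsilyloxy)-10-phenyldec-1-en-1-yl]-5,6-dihydro-2H-pyran-2-one, via hydroxy Z-enoate 27 (not isolated)
Conditions: DDQ, CH2Cl2/pH 7 buffer, 0 °C → rt; then PPTS (10 mol%), CH2Cl2, rt
Reagents that add atoms: none
Why: DDQ oxidises the electron-rich naphthylmethyl ether to an oxocarbenium ion that water hydrolyses; the freed C5 hydroxyl lies cis to the ester across the Z C2=C3 bond and should close the six-membered lactone by acid-catalysed transesterification, with the silyl ethers left in place.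

Step 17
Reactants: 28 (6S)-6-[(1Z,4R,6S,8R)-4,6,8-tris(tert-butyldimethylsilyloxy)-10-phenyldec-1-en-1-yl]-5,6-dihydro-2H-pyran-2-one
Product: 29 (6S)-6-[(1Z,4R,6S,8R)-4,6,8-trihydroxy-10-phenyldec-1-en-1-yl]-5,6-dihydro-2H-pyran-2-one
Conditions: HF (48% aq.), MeCN, 0 °C → rt
Reagents that add atoms: none
Why: Acidic fluoride desilylation; basic fluoride is avoided because the unsaturated lactone is prone to elimination and ring opening, whereas HF in MeCN should leave the lactone, the Z alkene and all four stereocentres untouched.

## Compound list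

1 | 4-(tert-butyldimethylsilyloxy)butanal | O=CCCCO[Si](C)(C)C(C)(C)C | starting material
2 | nitrosobenzene | O=Nc1ccccc1 | starting material
3 | triethyl phosphonoacetate | CCOC(=O)CP(=O)(OCC)OCC | starting material
4 | (2S)-2-(anilinooxy)-4-(tert-butyldimethylsilyloxy)butanal | O=C[C@@H](ONc1ccccc1)CCO[Si](C)(C)C(C)(C)C | intermediate (not isolated)
5 | ethyl (2E,4S)-4-(anilinooxy)-6-(tert-butyldimethylsilyloxy)hex-2-enoate | CCOC(=O)/C=C/[C@@H](ONc1ccccc1)CCO[Si](C)(C)C(C)(C)C | intermediate
6 | ethyl (2E,4S)-6-(tert-butyldimethylsilyloxy)-4-hydroxyhex-2-enoate | CCOC(=O)/C=C/[C@@H](O)CCO[Si](C)(C)C(C)(C)C | intermediate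
7 | naphthalen-2-ylmethyl 2,2,2-trichloroacetimidate | N=C(OCc1ccc2ccccc2c1)C(Cl)(Cl)Cl | starting material
8 | ethyl (2E,4S)-6-(tert-butyldimethylsilyloxy)-4-(naphthalen-2-ylmethoxy)hex-2-enoate | CCOC(=O)/C=C/[C@@H](OCc1ccc2ccccc2c1)CCO[Si](C)(C)C(C)(C)C | intermediate
9 | (2E,4S)-6-(tert-butyldimethylsilyloxy)-4-(naphthalen-2-ylmethoxy)hex-2-en-1-ol | OC/C=C/[C@@H](OCc1ccc2ccccc2c1)CCO[Si](C)(C)C(C)(C)C | intermediate
10 | tributyltin hydride | CCCC[SnH](CCCC)CCCC | starting material
11 | (2E,4S)-6-(tert-butyldimethylsilyloxy)-4-(naphthalen-2-ylmethoxy)hex-2-en-1-yl methanesulfonate | CS(=O)(=O)OC/C=C/[C@@H](OCc1ccc2ccccc2c1)CCO[Si](C)(C)C(C)(C)C | intermediate (not isolated)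
12 | tributyl[(2E,4S)-6-(tert-butyldimethylsilyloxy)-4-(naphthalen-2-ylmethoxy)hex-2-en-1-yl]stannane | CC(C)(C)[Si](C)(C)OCC[C@@H](/C=C/C[Sn](CCCC)(CCCC)CCCC)OCc1ccc2ccccc2c1 | intermediate
13 | ethyl 3-oxo-5-phenylpentanoate | CCOC(=O)CC(=O)CCc1ccccc1 | starting material
14 | ethyl (3R)-3-hydroxy-5-phenylpentanoate | CCOC(=O)C[C@H](O)CCc1ccccc1 | intermediate
15 | tert-butyl acetate | CC(=O)OC(C)(C)C | starting material
16 | tert-butyl (5R)-5-hydroxy-3-oxo-7-phenylheptanoate | CC(C)(C)OC(=O)CC(=O)C[C@H](O)CCc1ccccc1 | intermediate
17 | tert-butyl (3S,5R)-3,5-dihydroxy-7-phenylheptanoate | CC(C)(C)OC(=O)C[C@@H](O)C[C@H](O)CCc1ccccc1 | intermediate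
18 | tert-butyl (3S,5R)-3,5-bis(tert-butyldimethylsilyloxy)-7-phenylheptanoate | CC(C)(C)OC(=O)C[C@@H](O[Si](C)(C)C(C)(C)C)C[C@H](O[Si](C)(C)C(C)(C)C)CCc1ccccc1 | intermediate
19 | (3S,5R)-3,5-bis(tert-butyldimethylsilyloxy)-7-phenylheptanal | O=CC[C@@H](O[Si](C)(C)C(C)(C)C)C[C@H](O[Si](C)(C)C(C)(C)C)CCc1ccccc1 | intermediate
20 | trichloro[(3S,4S)-6-(tert-butyldimethylsilyloxy)-4-(naphthalen-2-ylmethoxy)hex-1-en-3-yl]stannane, ether oxygen coordinated to tin | C=C[C@H]([Sn](Cl)(Cl)Cl)[C@@H](OCc1ccc2ccccc2c1)CCO[Si](C)(C)C(C)(C)C | intermediate (not isolated)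
21 | (3S,4Z,7R,9R,11R)-1,9,11-tris(tert-butyldimethylsilyloxy)-3-(naphthalen-2-ylmethoxy)-13-phenyltridec-4-en-7-ol | CC(C)(C)[Si](C)(C)OCC[C@@H](/C=C\C[C@@H](O)C[C@@H](O[Si](C)(C)C(C)(C)C)C[C@H](O[Si](C)(C)C(C)(C)C)CCc1ccccc1)OCc1ccc2ccccc2c1 | intermediate
22 | (3S,4Z,7R,9S,11R)-1,7,9,11-tetrakis(tert-butyldimethylsilyloxy)-3-(naphthalen-2-ylmethoxy)-13-phenyltridec-4-ene | CC(C)(C)[Si](C)(C)OCC[C@@H](/C=C\C[C@@H](O[Si](C)(C)C(C)(C)C)C[C@@H](O[Si](C)(C)C(C)(C)C)C[C@H](O[Si](C)(C)C(C)(C)C)CCc1ccccc1)OCc1ccc2ccccc2c1 | intermediate
23 | (3S,4Z,7R,9S,11R)-7,9,11-tris(tert-butyldimethylsilyloxy)-3-(naphthalen-2-ylmethoxy)-13-phenyltridec-4-en-1-ol | OCC[C@@H](/C=C\C[C@@H](O[Si](C)(C)C(C)(C)C)C[C@@H](O[Si](C)(C)C(C)(C)C)C[C@H](O[Si](C)(C)C(C)(C)C)CCc1ccccc1)OCc1ccc2ccccc2c1 | intermediate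
24 | (3S,4Z,7R,9S,11R)-7,9,11-tris(tert-butyldimethylsilyloxy)-3-(naphthalen-2-ylmethoxy)-13-phenyltridec-4-enal | O=CC[C@@H](/C=C\C[C@@H](O[Si](C)(C)C(C)(C)C)C[C@@H](O[Si](C)(C)C(C)(C)C)C[C@H](O[Si](C)(C)C(C)(C)C)CCc1ccccc1)OCc1ccc2ccccc2c1 | intermediate
25 | methyl bis(2,2,2-trifluoroethoxy)phosphorylacetate | COC(=O)CP(=O)(OCC(F)(F)F)OCC(F)(F)F | starting material
26 | methyl (2Z,5S,6Z,9R,11S,13R)-9,11,13-tris(tert-butyldimethylsilyloxy)-5-(naphthalen-2-ylmethoxy)-15-phenylpentadeca-2,6-dienoate | COC(=O)/C=C\C[C@@H](/C=C\C[C@@H](O[Si](C)(C)C(C)(C)C)C[C@@H](O[Si](C)(C)C(C)(C)C)C[C@H](O[Si](C)(C)C(C)(C)C)CCc1ccccc1)OCc1ccc2ccccc2c1 | intermediate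
27 | methyl (2Z,5S,6Z,9R,11S,13R)-9,11,13-tris(tert-butyldimethylsilyloxy)-5-hydroxy-15-phenylpentadeca-2,6-dienoate | COC(=O)/C=C\C[C@H](O)/C=C\C[C@@H](O[Si](C)(C)C(C)(C)C)C[C@@H](O[Si](C)(C)C(C)(C)C)C[C@H](O[Si](C)(C)C(C)(C)C)CCc1ccccc1 | intermediate (not isolated)
28 | (6S)-6-[(1Z,4R,6S,8R)-4,6,8-tris(tert-butyldimethylsilyloxy)-10-phenyldec-1-en-1-yl]-5,6-dihydro-2H-pyran-2-one | O=C1C=CC[C@@H](/C=C\C[C@@H](O[Si](C)(C)C(C)(C)C)C[C@@H](O[Si](C)(C)C(C)(C)C)C[C@H](O[Si](C)(C)C(C)(C)C)CCc2ccccc2)O1 | intermediate
29 | (6S)-6-[(1Z,4R,6S,8R)-4,6,8-trihydroxy-10-phenyldec-1-en-1-yl]-5,6-dihydro-2H-pyran-2-one | O=C1C=CC[C@@H](/C=C\C[C@@H](O)C[C@@H](O)C[C@H](O)CCc2ccccc2)O1 | target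

## Step count and least certain steps

Total step count: 17 (steps 1–5 to 12, steps 6–10 to 19, step 11, steps 12–17). Longest linear sequence: 12 steps (from 1 or from 13 to 29).

Step 11 (key step). What may go wrong: collapse of the β-alkoxy allyltin trichloride by 1,2-elimination or protodestannylation before it meets the aldehyde; erosion of facial selectivity if the bulky C11 silyl ether opposes the chelate-controlled chair; Lewis-acid loss of the primary silyl ether. The fallback sets out from 19 and returns at 22; it keeps the C8–C9 bond but builds the alkene from an alkyne. 19 is propargylated with allenyltributylstannane under Ti(OiPr)4/(R)-BINOL catalysis (Re-face attack is what 9R requires) to give the homopropargylic alcohol (4R,6R,8R)-6,8-bis(tert-butyldimethylsilyloxy)-10-phenyldec-1-yn-4-ol F1. Silylation (TBSOTf, 2,6-lutidine) gives the tris-silyl ether F2. Its lithium acetylide (n-BuLi, THF, −78 °C) is acylated with N-methoxy-N-methyl-3-(tert-butyldimethylsilyloxy)propanamide to give the ynone F3. Transfer hydrogenation with RuCl[(S,S)-TsDPEN](p-cymene) in iPrOH sets C5 and gives the propargylic alcohol F4. NaH and 2-(bromomethyl)naphthalene give the naphthylmethyl ether F5. Semihydrogenation (H2, Pd/CaCO3 poisoned with Pb(OAc)2, quinoline) gives 22.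

Step 5. What may go wrong: attack of the stannyl anion at the internal allylic carbon, electron transfer leading to reductive loss of the naphthylmethoxy group, or scrambling of the alkene geometry. The fallback sets out from 9 and returns at 12. 9 is converted (NaH, CS2, MeI) into the O-allyl S-methyl xanthate F6. On gentle warming this undergoes [3,3]-sigmatropic rearrangement to the transposed S-allyl S-methyl dithiocarbonate F7. Tributyltin hydride with AIBN in refluxing benzene then adds a stannyl radical to the terminal alkene carbon and expels the sulfur group with allylic transposition, which should give 12 as an E-rich mixture; the alkene geometry is lost anyway on transmetalation to 20.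

Step 3. What may go wrong: acid-promoted loss of the primary silyl ether, or rearrangement of the imidate to the N-alkyl amide faster than transfer to a weakly nucleophilic hydroxyl. The fallback sets out from 6 and returns at 9; the ether is made by Williamson alkylation after the enoate has gone. 6 is reduced (iBu2AlH, CH2Cl2, −78 °C) to (2E,4S)-6-(tert-butyldimethylsilyloxy)hex-2-ene-1,4-diol F8. The primary allylic hydroxyl is acylated selectively (pivaloyl chloride, pyridine, −20 °C) to give the mono-pivalate F9. NaH and 2-(bromomethyl)naphthalene with Bu4NI give the naphthylmethyl ether pivalate F10. iBu2AlH at −78 °C removes the pivalate and gives 9.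

Step 13. What may go wrong: concurrent cleavage or migration of secondary silyl ethers, above all the less hindered one on C9, or incomplete conversion. The fallback sets out from 22 and returns at 29; it replaces selective deprotection by selective oxidation. All four silyl ethers are removed (HF·pyridine in excess, THF) to give the tetraol F11. TEMPO with PhI(OAc)2 oxidises only the primary alcohol and gives the trihydroxy aldehyde F12. Still–Gennari olefination with an excess of the potassium salt of 25 gives the trihydroxy Z-enoate F13. DDQ followed by PPTS gives 29 directly.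

Step 10. What may go wrong: over-reduction to the primary alcohol or incomplete reduction of the hindered tert-butyl ester. The fallback sets out from 18 and returns at 19. 18 is reduced fully (LiAlH4, Et2O, 0 °C) to (3R,5R)-3,5-bis(tert-butyldimethylsilyloxy)-7-phenylheptan-1-ol F14, which is oxidised with Dess–Martin periodinane to 19.

## Further compounds

F1 | step 11 | (4R,6R,8R)-6,8-bis(tert-butyldimethylsilyloxy)-10-phenyldec-1-yn-4-ol | C#CC[C@@H](O)C[C@@H](O[Si](C)(C)C(C)(C)C)C[C@H](O[Si](C)(C)C(C)(C)C)CCc1ccccc1
F2 | step 11 | (4R,6S,8R)-4,6,8-tris(tert-butyldimethylsilyloxy)-10-phenyldec-1-yne | C#CC[C@@H](O[Si](C)(C)C(C)(C)C)C[C@@H](O[Si](C)(C)C(C)(C)C)C[C@H](O[Si](C)(C)C(C)(C)C)CCc1ccccc1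
F3 | step 11 | (7R,9S,11R)-1,7,9,11-tetrakis(tert-butyldimethylsilyloxy)-13-phenyltridec-4-yn-3-one | CC(C)(C)[Si](C)(C)OCCC(=O)C#CC[C@@H](O[Si](C)(C)C(C)(C)C)C[C@@H](O[Si](C)(C)C(C)(C)C)C[C@H](O[Si](C)(C)C(C)(C)C)CCc1ccccc1
F4 | step 11 | (3S,7R,9S,11R)-1,7,9,11-tetrakis(tert-butyldimethylsilyloxy)-13-phenyltridec-4-yn-3-ol | CC(C)(C)[Si](C)(C)OCC[C@H](O)C#CC[C@@H](O[Si](C)(C)C(C)(C)C)C[C@@H](O[Si](C)(C)C(C)(C)C)C[C@H](O[Si](C)(C)C(C)(C)C)CCc1ccccc1
F5 | step 11 | (3S,7R,9S,11R)-1,7,9,11-tetrakis(tert-butyldimethylsilyloxy)-3-(naphthalen-2-ylmethoxy)-13-phenyltridec-4-yne | CC(C)(C)[Si](C)(C)OCC[C@H](OCc1ccc2ccccc2c1)C#CC[C@@H](O[Si](C)(C)C(C)(C)C)C[C@@H](O[Si](C)(C)C(C)(C)C)C[C@H](O[Si](C)(C)C(C)(C)C)CCc1ccccc1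
F6 | step 5 | O-[(2E,4S)-6-(tert-butyldimethylsilyloxy)-4-(naphthalen-2-ylmethoxy)hex-2-en-1-yl] S-methyl carbonodithioate | CSC(=S)OC/C=C/[C@@H](OCc1ccc2ccccc2c1)CCO[Si](C)(C)C(C)(C)C
F7 | step 5 | S-[(4S)-6-(tert-butyldimethylsilyloxy)-4-(naphthalen-2-ylmethoxy)hex-1-en-3-yl] S-methyl carbonodithioate (both epimers at C3) | CSC(=O)SC(C=C)[C@@H](OCc1ccc2ccccc2c1)CCO[Si](C)(C)C(C)(C)C
F8 | step 3 | (2E,4S)-6-(tert-butyldimethylsilyloxy)hex-2-ene-1,4-diol | OC/C=C/[C@@H](O)CCO[Si](C)(C)C(C)(C)C
F9 | step 3 | (2E,4S)-6-(tert-butyldimethylsilyloxy)-4-hydroxyhex-2-en-1-yl 2,2-dimethylpropanoate | CC(C)(C)C(=O)OC/C=C/[C@@H](O)CCO[Si](C)(C)C(C)(C)C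
F10 | step 3 | (2E,4S)-6-(tert-butyldimethylsilyloxy)-4-(naphthalen-2-ylmethoxy)hex-2-en-1-yl 2,2-dimethylpropanoate | CC(C)(C)C(=O)OC/C=C/[C@@H](OCc1ccc2ccccc2c1)CCO[Si](C)(C)C(C)(C)C
F11 | step 13 | (3S,4Z,7R,9S,11R)-3-(naphthalen-2-ylmethoxy)-13-phenyltridec-4-ene-1,7,9,11-tetraol | OCC[C@@H](/C=C\C[C@@H](O)C[C@@H](O)C[C@H](O)CCc1ccccc1)OCc1ccc2ccccc2c1
F12 | step 13 | (3S,4Z,7R,9S,11R)-7,9,11-trihydroxy-3-(naphthalen-2-ylmethoxy)-13-phenyltridec-4-enal | O=CC[C@@H](/C=C\C[C@@H](O)C[C@@H](O)C[C@H](O)CCc1ccccc1)OCc1ccc2ccccc2c1
F13 | step 13 | methyl (2Z,5S,6Z,9R,11S,13R)-9,11,13-trihydroxy-5-(naphthalen-2-ylmethoxy)-15-phenylpentadeca-2,6-dienoate | COC(=O)/C=C\C[C@@H](/C=C\C[C@@H](O)C[C@@H](O)C[C@H](O)CCc1ccccc1)OCc1ccc2ccccc2c1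
F14 | step 10 | (3R,5R)-3,5-bis(tert-butyldimethylsilyloxy)-7-phenylheptan-1-ol | OCC[C@@H](O[Si](C)(C)C(C)(C)C)C[C@H](O[Si](C)(C)C(C)(C)C)CCc1ccccc1
A1 | alternative 1 | chloroacetaldehyde | ClCC=O
A2 | alternative 1 | acetaldehyde | CC=O
A3 | alternative 1 | (4R,6S)-6-(chloromethyl)tetrahydro-2H-pyran-2,4-diol | ClC[C@@H]1C[C@@H](O)CC(O)O1
A4 | alternative 2 | cis-3,5-bis(tert-butyldimethylsilyloxy)cyclohexanone (meso) | O=C1C[C@@H](O[Si](C)(C)C(C)(C)C)C[C@@H](O[Si](C)(C)C(C)(C)C)C1
A5 | alternative 2 | (4R,6S)-4,6-bis(tert-butyldimethylsilyloxy)oxepan-2-one | O=C1OC[C@@H](O[Si](C)(C)C(C)(C)C)C[C@@H](O[Si](C)(C)C(C)(C)C)C1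
A6 | alternative 3 | {[(3S)-5-(4-methoxybenzyloxy)pent-1-en-3-yl]oxy}{[(4R,6S,8R)-6,8-bis(tert-butyldimethylsilyloxy)-10-phenyldec-1-en-4-yl]oxy}di(propan-2-yl)silane | COc1ccc(COCC[C@@H](C=C)O[Si](C(C)C)(C(C)C)O[C@H](CC=C)C[C@@H](O[Si](C)(C)C(C)(C)C)C[C@H](O[Si](C)(C)C(C)(C)C)CCc2ccccc2)cc1
A7 | alternative 3 | eight-membered Z-silaketal (1,3-dioxa-2-silacyclooct-5-ene) carrying C3 to C15, O5 and O9 bridged by di(propan-2-yl)silylene, C3 as 4-methoxybenzyl ether | COc1ccc(COCC[C@H]3/C=C\C[C@H](C[C@@H](O[Si](C)(C)C(C)(C)C)C[C@H](O[Si](C)(C)C(C)(C)C)CCc2ccccc2)O[Si](C(C)C)(C(C)C)O3)cc1
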